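The partner was what I watched in this flask, where a single-handed catalyst meets a racemate.

| flask | left-handed substrate | right-handed substrate | partner | precatalyst | added ligand | remark |
|---|---|---|---|---|---|---|
| winter | 0.23 M | 0.23 M | 1.2 equiv | 1 mol% | 9.6 mM | run made earlier |
| spring | 0.23 M | 0.23 M | 1.2 equiv | 4 mol% | 9.6 mM | run made earlier |
| dusk | 0.23 M | 0.23 M | 2.4 equiv | 2 mol% | 9.6 mM | run made earlier |
| flask | 0.23 M | 0.23 M | 1.20 equiv | 2 mol% | 9.6 mM |  |

| run | time / min | left-handed product / % | left-handed substrate / % |
|---|---|---|---|
| winter | 0.667 | 0.2 | 49.7 |
| winter | 1.33 | 0.6 | 50.1 |
| winter | 2.00 | 0.5 | 49.5 |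
| winter | 2.50 | 0.3 | 50.3 |
| winter | 3.00 | 1.9 | 48.0 |
| winter | 4.00 | 0.9 | 46.3 |
| spring | 0.250 | 1.3 | 48.6 |
| spring | 0.500 | 1.9 | 50.6 |
| spring | 0.833 | 1.0 | 47.8 |
| spring | 1.33 | 1.1 | 48.0 |
| spring | 2.00 | 2.0 | 47.8 |
| spring | 4.00 | 8.0 | 42.5 |
| dusk | 0.667 | 0 | 47.9 |
| dusk | 1.33 | 1.8 | 46.6 |
| dusk | 2.00 | 4.4 | 44.4 |
| dusk | 3.00 | 9.8 | 38.8 |
| dusk | 4.00 | 13.4 | 35.3 |

(scatter of a reading: 1 percentage point)

* factor on the rate of making left-handed product when 50% of the left-handed substrate and right-handed substrate together are converted if partner is charged twice over
* factor on the rate when 50% of the left-handed substrate and right-handed substrate together are converted if precatalyst is charged at 10 mol% instead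

- catalyst is single-handed; left-handed substrate and right-handed substrate are mirror images of each other, charged as a racemate, each of them at the stated concentration
- steps under discussion: partner + catalyst + right-handed substrate -> catalyst + right-handed product; partner + catalyst + left-handed substrate -> catalyst + left-handed product; partner + precatalyst -> catalyst + spent reagent; catalyst + added ligand <-> idle complex

Partner enters the activation of precatalyst and both product-forming steps, each to the first power, so I read its charge as the speed of a clock. With loading and added ligand held fixed, the course of catalyst and substrate against conversion should then stay the same.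

Two ways gave me one number to test this: the left-handed product of a 2 mol%, 1.20 equiv flask at 4.00 min. The spring run, scaled by loading, gives

4.00%

The dusk run has a clock 2.00 times as fast, so its 2.00 min stands for 4.00 min, and it reads

4.4%

With a scatter of 1 percentage point, these two readings from different runs agreed, so I kept the clock, and with it the scaling by loading. At equal conversion, then, flasks with the same loading and added ligand but different partner should hold the same catalyst and substrate, and differ in the partner left.

Partner is the limiting reagent in this flask, 0.276 M against 0.460 M of substrate together. At the 50% mark it stands at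

0.0460 M as charged, 0.322 M doubled

This partner margin, the partner left at the mark, gave me a factor of 7.00. Activation takes at most 4.60 mM from each flask, which would raise it to 7.67. For precatalyst I made no such balance; the charges stand 5.00 to one.

The forecast gave 2.71 for doubled partner and 12.4 for precatalyst, “taking mol% and equiv on total substrate, 0.46 M”. There we parted, for I took the equivalents and the loading on left-handed substrate.

The flask gave 7.40 for doubled partner and 2.51 for precatalyst.

    partner + catalyst + right-handed substrate → catalyst + right-handed product (k = 1.80 M⁻² s⁻¹)
    partner + catalyst + left-handed substrate → catalyst + left-handed product (k = 4.90 M⁻² s⁻¹)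
    partner + precatalyst → catalyst + spent reagent (k = 0.00420 M⁻¹ s⁻¹)
    catalyst + added ligand ⇌ idle complex, settled at all times (K = 85.0 M⁻¹)

At 30.0 min, close to the 28.3 min of the mark, this flask held 0.00291 M of spent reagent, each unit of it one partner used in activation. Taken as an estimate from both margins, the doubled flask holding the same at equal conversion by the clock, that gives

7.41

The earlier runs and the new flask were computed with made-up constants; the scatter is artificial.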